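**Retrosynthetic overview**
1. The target is a linear trimer. A central 2,4,6-trihydroxyphenyl isobutyl ketone ring (ring B) carries the same hexasubstituted ring (A and A′) at C3 and at C5, each through a CH2 bridge. Both ArCH2–C(ring B) bonds are cut at once, giving phlorisovalerophenone and two molecules of one o-quinone methide, stored as its dimethylamine adduct (a phenolic Mannich base).
2. Enabling feature: ring B has a mirror plane through C1 (acyl) and C4 (OH), so C3–H and C5–H are equivalent nucleophilic carbons, each flanked by two OH groups. Each bridge CH2 sits on a ring-A carbon flanked by two phenolic OH groups (a latent o-quinone methide). Ring A has no other free position, so it can act only as the electrophile.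
3. The Mannich base comes from 1-(4,6-dihydroxy-2-methoxy-3-methylphenyl)-3-methylbutan-1-one by aminomethylation of its only ring C–H. That ketone comes from 2-methylphloroglucinol by C-acylation, 4,6-bis-O-benzylation, O-methylation of the remaining chelated 2-OH and hydrogenolysis.
4. Phlorisovalerophenone comes from phloroglucinol by C-acylation.
5. No ring is formed in the route. The three benzene rings are bought (phloroglucinol once, 2-methylphloroglucinol twice) and are joined in the last step in the order A + B, then AB + A′.

Key step: step 7

Remark: the structure has no stereocentre and no configurationally stable axis, and it has a mirror plane. It is therefore achiral, the SMILES defines a single species, and no step has to control configuration.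

**Step 1**
Reactants: 1 phloroglucinol (benzene-1,3,5-triol); 2 isovaleryl chloride (3-methylbutanoyl chloride)
Product: 3 phlorisovalerophenone, 3-methyl-1-(2,4,6-trihydroxyphenyl)butan-1-one
Conditions: AlCl3 (3.5 equiv), CH2Cl2/MeNO2, 0 °C to 40 °C; ice/2 M HCl
Reagents that add atoms: none
Why: Friedel–Crafts C-acylation of the threefold symmetric, triply activated ring can give only one regioisomer, and the chelated aryl ketone–aluminium complex deactivates the ring against a second acylation.

**Step 2**
Reactants: 4 2-methylphloroglucinol (2-methylbenzene-1,3,5-triol); 2 isovaleryl chloride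
Product: 5 3-methyl-1-(2,4,6-trihydroxy-3-methylphenyl)butan-1-one
Conditions: AlCl3 (3.5 equiv), CH2Cl2/MeNO2, 0 °C to 40 °C; ice/2 M HCl
Reagents that add atoms: none
Why: Friedel–Crafts C-acylation; the two free ring positions of 4 are equivalent by symmetry, so only one monoketone can form.

**Step 3**
Reactants: 5 3-methyl-1-(2,4,6-trihydroxy-3-methylphenyl)butan-1-one
Product: 6 1-[4,6-bis(benzyloxy)-2-hydroxy-3-methylphenyl]-3-methylbutan-1-one
Conditions: BnBr (2.1 equiv), K2CO3 (2.2 equiv), DMF, rt
Reagents that add atoms: benzyl bromide, BrCc1ccccc1
Why: Williamson etherification under weak base, in which the non-chelated 4-OH should react first and the 6-OH (next to the ring C–H) second, while the 2-OH, buttressed between the C3 methyl group and the carbonyl, keeps its strong hydrogen bond and stays free, as is known for the partial alkylation of 3-methylphloracylphenones.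

**Step 4**
Reactants: 6 1-[4,6-bis(benzyloxy)-2-hydroxy-3-methylphenyl]-3-methylbutan-1-one
Product: 7 1-[4,6-bis(benzyloxy)-2-methoxy-3-methylphenyl]-3-methylbutan-1-one
Conditions: MeI (3 equiv), K2CO3 (3 equiv), DMF, 50 °C
Reagents that add atoms: methyl iodide, CI
Why: Williamson O-methylation of the only remaining phenol under forcing but weakly basic conditions; K2CO3 does not enolise the aryl alkyl ketone, so C-methylation is not expected and the benzyl ethers are inert.

**Step 5**
Reactants: 7 1-[4,6-bis(benzyloxy)-2-methoxy-3-methylphenyl]-3-methylbutan-1-one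
Product: 8 1-(4,6-dihydroxy-2-methoxy-3-methylphenyl)-3-methylbutan-1-one
Conditions: H2 (1 atm), 10% Pd/C, EtOAc/MeOH, rt
Reagents that add atoms: none
Why: Catalytic hydrogenolysis of the two benzyl aryl ethers; the hindered, electron-rich aryl ketone and the aryl methyl ether should not react at 1 atm and rt.

**Step 6**
Reactants: 8 1-(4,6-dihydroxy-2-methoxy-3-methylphenyl)-3-methylbutan-1-one
Product: 9 1-{3-[(dimethylamino)methyl]-2,4-dihydroxy-6-methoxy-5-methylphenyl}-3-methylbutan-1-one
Conditions: 37% aq CH2O (1.1 equiv) and 40% aq Me2NH (1.5 equiv), premixed, EtOH, 0 °C to rt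
Reagents that add atoms: formaldehyde, C=O; dimethylamine, CNC
Why: Phenolic Mannich reaction; the only ring C–H of 8 lies between two OH groups and is the sole site for the preformed aminomethylating agent, and the low temperature and excess amine keep the product from losing amine prematurely.

**Step 7**
Reactants: 9 1-{3-[(dimethylamino)methyl]-2,4-dihydroxy-6-methoxy-5-methylphenyl}-3-methylbutan-1-one (2.1 equiv); 3 phlorisovalerophenone (1.0 equiv)
Product: 12 1-[3,5-bis({2,6-dihydroxy-4-methoxy-3-methyl-5-(3-methylbutanoyl)phenyl}methyl)-2,4,6-trihydroxyphenyl]-3-methylbutan-1-one (target), via o-quinone methide 5-hydroxy-3-methoxy-2-methyl-4-(3-methylbutanoyl)-6-methylidenecyclohexa-2,4-dien-1-one 10 (not isolated), via mono-bridged dimer 1-[3-({2,6-dihydroxy-4-methoxy-3-methyl-5-(3-methylbutanoyl)phenyl}methyl)-2,4,6-trihydroxyphenyl]-3-methylbutan-1-one 11 (not isolated)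
Conditions: 9 added portionwise to 3, 1,4-dioxane, 90 °C, N2 sparge (removes Me2NH)
Reagents that add atoms: none
Why: Proton transfer from the acidic, non-chelated OH next to the CH2N group of 9 to nitrogen and E1cB-type loss of volatile Me2NH should unmask o-quinone methide 10, whose exocyclic CH2 is attacked by C3 of the phenolate/enol form of 3 (conjugate addition, then re-aromatising tautomerisation of both rings) to give 11. The remaining C5–H of the central ring of 11, equivalent by symmetry to the first site and still flanked by two OH groups, then adds to the CH2 of a second molecule of 10, which forms the second ArCH2–C(central ring) bond and joins the two-ring fragment 11 to the third ring, so that three building blocks and both bridges are assembled two-directionally in one operation. The closest known reaction type is the C-alkylation of acylphloroglucinols, naphthols and cyclic 1,3-dicarbonyl compounds with phenolic Mannich bases (o-quinone methide Michael addition), the usual entry to unsymmetrical methylene-bridged acylphloroglucinol dimers. No ring is closed and no stereocentre is created. The step needs cross- instead of homo-coupling, C- instead of O-alkylation and double instead of single alkylation: 9 and 10 have no ring C–H and can act only as electrophile, 3 and 11 have no leaving group and can act only as nucleophile, O-adducts revert to 10 whereas C-adducts are locked by aromatisation, and after two alkylations no ring C–H is left. Sparging out Me2NH makes the elimination irreversible and keeps the medium nearly neutral, which should slow retro-Michael exchange of the bridges.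

**Compound list**
1 | phloroglucinol | Oc1cc(O)cc(O)c1 | starting material
2 | isovaleryl chloride | CC(C)CC(=O)Cl | starting material
3 | phlorisovalerophenone, 3-methyl-1-(2,4,6-trihydroxyphenyl)butan-1-one | CC(C)CC(=O)c1c(O)cc(O)cc1O | intermediate
4 | 2-methylphloroglucinol | Cc1c(O)cc(O)cc1O | starting material
5 | 3-methyl-1-(2,4,6-trihydroxy-3-methylphenyl)butan-1-one | CC(C)CC(=O)c1c(O)cc(O)c(C)c1O | intermediate
6 | 1-[4,6-bis(benzyloxy)-2-hydroxy-3-methylphenyl]-3-methylbutan-1-one | CC(C)CC(=O)c1c(OCc2ccccc2)cc(OCc2ccccc2)c(C)c1O | intermediate
7 | 1-[4,6-bis(benzyloxy)-2-methoxy-3-methylphenyl]-3-methylbutan-1-one | CC(C)CC(=O)c1c(OCc2ccccc2)cc(OCc2ccccc2)c(C)c1OC | intermediate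
8 | 1-(4,6-dihydroxy-2-methoxy-3-methylphenyl)-3-methylbutan-1-one | CC(C)CC(=O)c1c(O)cc(O)c(C)c1OC | intermediate
9 | 1-{3-[(dimethylamino)methyl]-2,4-dihydroxy-6-methoxy-5-methylphenyl}-3-methylbutan-1-one | CC(C)CC(=O)c1c(O)c(CN(C)C)c(O)c(C)c1OC | intermediate
10 | 5-hydroxy-3-methoxy-2-methyl-4-(3-methylbutanoyl)-6-methylidenecyclohexa-2,4-dien-1-one (o-quinone methide) | C=C1C(=O)C(C)=C(OC)C(C(=O)CC(C)C)=C1O | intermediate
11 | 1-[3-({2,6-dihydroxy-4-methoxy-3-methyl-5-(3-methylbutanoyl)phenyl}methyl)-2,4,6-trihydroxyphenyl]-3-methylbutan-1-one | CC(C)CC(=O)c1c(O)cc(O)c(Cc2c(O)c(C)c(OC)c(C(=O)CC(C)C)c2O)c1O | intermediate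
12 | 1-[3,5-bis({2,6-dihydroxy-4-methoxy-3-methyl-5-(3-methylbutanoyl)phenyl}methyl)-2,4,6-trihydroxyphenyl]-3-methylbutan-1-one | COc1c(C)c(O)c(Cc2c(O)c(Cc3c(O)c(C)c(OC)c(C(=O)CC(C)C)c3O)c(O)c(C(=O)CC(C)C)c2O)c(O)c1C(=O)CC(C)C | target

**Total step count:** 7
**Longest linear sequence:** 6 steps (steps 2, 3, 4, 5, 6 and 7, from 2-methylphloroglucinol)

**Steps most likely to fail**

1. Step 7.
- What may go wrong: bridges that have already formed may cleave by retro-Michael reaction in their phenolate form and re-add in another sense, which exchanges the methylene bridges. The aminomethyl group may be transferred from 9 to 3. The quinone methide may be captured by itself. The reaction may stall after the first alkylation.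
- Fallback: an amine-free, cationic union through a temporary boron-containing ring. It sets out from 8. Boronic-acid-templated ortho-hydroxymethylation (PhB(OH)2, paraformaldehyde, cat. propionic acid, toluene, Dean–Stark) should give 1-(5-hydroxy-7-methoxy-8-methyl-2-phenyl-4H-1,3,2-benzodioxaborin-6-yl)-3-methylbutan-1-one F1, a neutral and isolable storage form of the same benzylic electrophile. F1 (2.1 equiv) would then be ionised with BF3·OEt2 in CH2Cl2/MeCN at −20 to 0 °C in the presence of 3 (1.0 equiv). This is a double Friedel–Crafts benzylation at the same two carbons of the central ring. Because no base and no phenolate are present, the retro-Michael channel is closed. Aqueous work-up hydrolyses the aryl boronate esters, and the route is rejoined at 12.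

2. Step 3.
- What may go wrong: poor discrimination between the two hydroxyl groups ortho to the ketone, and competing C-benzylation at the free ring carbon.
- Fallback: the regiochemical question is removed by starting from a symmetric ketone and bringing in the C-methyl group afterwards. It sets out from 3, whose two ortho-OH groups are equivalent. Bis-benzylation (BnBr, K2CO3, DMF) should give 1-[2,4-bis(benzyloxy)-6-hydroxyphenyl]-3-methylbutan-1-one F2. Iodination ortho to the free, chelated OH (NIS, cat. TFA, MeCN, 0 °C) should give 1-[4,6-bis(benzyloxy)-2-hydroxy-3-iodophenyl]-3-methylbutan-1-one F3. O-methylation (MeI, K2CO3, DMF) should give 1-[4,6-bis(benzyloxy)-3-iodo-2-methoxyphenyl]-3-methylbutan-1-one F4. Suzuki–Miyaura methylation (trimethylboroxine, Pd(OAc)2/SPhos, K2CO3, dioxane/H2O, 100 °C) rejoins the route at 7.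

3. Step 6.
- What may go wrong: the nascent Mannich base may lose amine early and be captured by unreacted 8, which is self-condensation through a formaldehyde-derived bridge.
- Fallback: the aminomethyl group is built without formaldehyde, at the aldehyde oxidation level. It sets out from 8. Vilsmeier–Haack formylation (POCl3, DMF, MeCN, 0 °C to rt; aqueous hydrolysis) at the only free ring carbon should give 2,6-dihydroxy-4-methoxy-3-methyl-5-(3-methylbutanoyl)benzaldehyde F5. Reductive amination (Me2NH in THF, NaBH(OAc)3, 1,2-dichloroethane, rt) rejoins the route at 9.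

**Further compounds**
F1 | step 7 | 1-(5-hydroxy-7-methoxy-8-methyl-2-phenyl-4H-1,3,2-benzodioxaborin-6-yl)-3-methylbutan-1-one | CC(C)CC(=O)c1c(O)c2COB(c3ccccc3)Oc2c(C)c1OC
F2 | step 3 | 1-[2,4-bis(benzyloxy)-6-hydroxyphenyl]-3-methylbutan-1-one | CC(C)CC(=O)c1c(O)cc(OCc2ccccc2)cc1OCc3ccccc3
F3 | step 3 | 1-[4,6-bis(benzyloxy)-2-hydroxy-3-iodophenyl]-3-methylbutan-1-one | CC(C)CC(=O)c1c(OCc2ccccc2)cc(OCc2ccccc2)c(I)c1O
F4 | step 3 | 1-[4,6-bis(benzyloxy)-3-iodo-2-methoxyphenyl]-3-methylbutan-1-one | CC(C)CC(=O)c1c(OCc2ccccc2)cc(OCc2ccccc2)c(I)c1OC
F5 | step 6 | 2,6-dihydroxy-4-methoxy-3-methyl-5-(3-methylbutanoyl)benzaldehyde | CC(C)CC(=O)c1c(O)c(C=O)c(O)c(C)c1OC
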